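## Retrosynthetic overview

1. (Chain numbered C1 = lactone C=O to C40; C35 = lactone CH–O, C36 = side-chain CH(CH3).) The only ring, the 36-membered lactone, is closed in step 17 by intramolecular B-alkyl Suzuki coupling (C3–C4), after the single free hydroxyl (C35) is esterified with (Z)-3-iodobut-2-enoic acid; the nine other carbinols travel as C–Bpin and are unmasked in the last step.
2. C32–C33: lithiation–borylation/1,2-metallate shift between the unprotected hydroxy carbamate C33–C40 and the primary boronate of the C4–C32 polyboronate.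
3. C4–C32: but-3-enyl carbamate is added six times by sparteine-controlled lithiation–borylation (C9, C13, C17, C21, C25, C29), alternating with alkene hydroboration (1,5-spacing) or asymmetric diboration (C7, C27; 1,3-spacing).
4. C33–C40: Markovnikov hydroboration of hex-1-ene (C36), then lithiation–borylation/oxidation with propane-1,3-diol bis-carbamate (C35).
5. Starting materials: but-3-en-1-ol, propane-1,3-diol, hex-1-ene, 5-bromopent-1-ene, (Z)-3-iodobut-2-enoic acid.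

**Conventions and assumption (one line):** the target is (2Z,7S,9R,13S,17R,21R,25S,27S,29S,33R,35R,36S); Bpin = pinacol boronate, Cb = N,N-diisopropylcarbamoyl; in every polyboronate each C–B centre has the spatial arrangement of the corresponding C–OH of the target; the Cu ligand (step 3) and Pt ligand (steps 5, 11) are the enantiomers that give the stated product configuration; (−)-sparteine gives the (S)-lithiated carbamate, borylation goes with retention and migration with inversion; the lithiated carbamates 13 and 17 are numbered where they are first made (steps 6 and 7), and the later homologations use the same reagent solution, prepared afresh from 2 in exactly the same way before the boronate is added.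

## Route

Step 1
Reactants: 1 but-3-en-1-ol
Product: 2 but-3-en-1-yl N,N-diisopropylcarbamate
Conditions: NaH, THF, 0 °C; iPr2NCOCl, reflux
Reagents that add atoms: N,N-diisopropylcarbamoyl chloride, CC(C)N(C(C)C)C(Cl)=O
Why: O-carbamoylation of the alkoxide (acyl substitution) installs the Hoppe carbamate that later directs α-lithiation and acts as the leaving group.

Step 2
Reactants: 3 propane-1,3-diol
Product: 4 propane-1,3-diyl bis(N,N-diisopropylcarbamate)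
Conditions: NaH (2.2 equiv), THF, 0 °C; iPr2NCOCl (2.2 equiv), reflux
Reagents that add atoms: N,N-diisopropylcarbamoyl chloride, CC(C)N(C(C)C)C(Cl)=O
Why: double O-carbamoylation (acyl substitution) gives a C3 unit in which one carbamate serves step 4 and the other step 15.

Step 3
Reactants: 5 hex-1-ene
Product: 6 (S)-2-(hexan-2-yl)-4,4,5,5-tetramethyl-1,3,2-dioxaborolane
Conditions: B2pin2, CuCl (5 mol%), P-chiral QuinoxP*-type bisphosphine (enantiomer giving the S-boronate), KOtBu (cat.), MeOH, THF, 0 °C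
Reagents that add atoms: bis(pinacolato)diboron, CC1(C)OB(OC1(C)C)B1OC(C)(C)C(C)(C)O1
Why: Cu-catalysed enantioselective Markovnikov hydroboration (protoboration) of an aliphatic 1-alkene places boron at C2 under ligand control and sets C36.

Step 4
Reactants: 4 propane-1,3-diyl bis(N,N-diisopropylcarbamate); 6 (S)-2-(hexan-2-yl)-4,4,5,5-tetramethyl-1,3,2-dioxaborolane
Product: 10 (3R,4S)-3-hydroxy-4-methyloctyl N,N-diisopropylcarbamate, via lithiated bis-carbamate 7 (not isolated), via boronate complex 8 (not isolated), via secondary boronate 9 (not isolated)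
Conditions: 4 (1.5 equiv), sBuLi, (−)-sparteine, Et2O, −78 °C, 5 h; 6, −78 °C; MgBr2·OEt2, reflux; then NaOH, H2O2, THF, 0 °C
Reagents that add atoms: hydrogen peroxide, OO
Why: Hoppe–Aggarwal lithiation–borylation: (−)-sparteine-controlled deprotonation gives (S)-7, borylation occurs with retention, the 1,2-metallate shift of the hexan-2-yl group (retention in the migrating group, inversion at the carbenoid carbon) sets C35 (R) next to C36 (S), and stereoretentive C–B oxidation frees the hydroxyl while the second carbamate survives.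

Step 5
Reactants: 11 5-bromopent-1-ene
Product: 12 (R)-2,2'-(5-bromopentane-1,2-diyl)bis(4,4,5,5-tetramethyl-1,3,2-dioxaborolane)
Conditions: B2pin2, Pt(dba)3 (1 mol%), TADDOL-derived phenylphosphonite (enantiomer giving this sense), THF, 60 °C
Reagents that add atoms: bis(pinacolato)diboron, CC1(C)OB(OC1(C)C)B1OC(C)(C)C(C)(C)O1
Why: Pt-catalysed enantioselective 1,2-diboration of a terminal alkene sets C7 under ligand control and supplies the primary C8 boronate.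

Step 6
Reactants: 12 (R)-2,2'-(5-bromopentane-1,2-diyl)bis(4,4,5,5-tetramethyl-1,3,2-dioxaborolane); 2 but-3-en-1-yl N,N-diisopropylcarbamate
Product: 15 C4–C12 bromo alkene bis(boronate), via lithiated carbamate 13 (not isolated), via boronate complex 14 (not isolated)
Conditions: 2, sBuLi, (−)-sparteine, Et2O, −78 °C, 5 h; 12, −78 °C; MgBr2·OEt2, reflux
Reagents that add atoms: none
Why: lithiation–borylation at the less hindered primary boron of the 1,2-bis(boronate) followed by 1,2-metallate rearrangement (C8 migrates from B to C9 with inversion at C9) sets C9 under reagent control.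

Step 7
Reactants: 15 C4–C12 bromo alkene bis(boronate); 2 but-3-en-1-yl N,N-diisopropylcarbamate
Product: 19 C4–C16 bromo alkene tris(boronate), via primary boronate 16 (not isolated), via lithiated carbamate 17 (not isolated), via boronate complex 18 (not isolated)
Conditions: HBpin, [Ir(cod)Cl]2 (1.5 mol%), dppm, CH2Cl2, rt; evaporate; then 2, sBuLi, (+)-sparteine, Et2O, −78 °C; MgBr2·OEt2, reflux
Reagents that add atoms: pinacolborane, [H]B1OC(C)(C)C(C)(C)O1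
Why: Ir-catalysed anti-Markovnikov hydroboration gives the primary C12 boronate (used crude once volatiles are removed), which alone is attacked by the (R)-lithiated carbamate, and the 1,2-metallate shift (lithiation–borylation) sets C13.

Step 8
Reactants: 19 C4–C16 bromo alkene tris(boronate); 2 but-3-en-1-yl N,N-diisopropylcarbamate
Product: 22 C4–C20 bromo alkene tetrakis(boronate), via primary boronate 20 (not isolated), via boronate complex 21 (not isolated)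
Conditions: HBpin, [Ir(cod)Cl]2, dppm, CH2Cl2, rt; evaporate; then 2, sBuLi, (+)-sparteine, Et2O, −78 °C (reagent solution as in step 7); MgBr2·OEt2, reflux
Reagents that add atoms: pinacolborane, [H]B1OC(C)(C)C(C)(C)O1
Why: the same hydroboration then lithiation–borylation/1,2-metallate shift, with the (R)-lithiated carbamate prepared from 2 as in step 7, adds the next C4 unit and sets C17 by reagent control.

Step 9
Reactants: 22 C4–C20 bromo alkene tetrakis(boronate); 2 but-3-en-1-yl N,N-diisopropylcarbamate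
Product: 25 C4–C24 bromo alkene pentakis(boronate), via primary boronate 23 (not isolated), via boronate complex 24 (not isolated)
Conditions: HBpin, [Ir(cod)Cl]2, dppm, CH2Cl2, rt; evaporate; then 2, sBuLi, (+)-sparteine, Et2O, −78 °C (reagent solution as in step 7); MgBr2·OEt2, reflux
Reagents that add atoms: pinacolborane, [H]B1OC(C)(C)C(C)(C)O1
Why: hydroboration then lithiation–borylation/1,2-metallate shift with the (R)-lithiated carbamate prepared from 2 as in step 7 sets C21 by reagent control.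

Step 10
Reactants: 25 C4–C24 bromo alkene pentakis(boronate); 2 but-3-en-1-yl N,N-diisopropylcarbamate
Product: 28 C4–C28 bromo alkene hexakis(boronate), via primary boronate 26 (not isolated), via boronate complex 27 (not isolated)
Conditions: HBpin, [Ir(cod)Cl]2, dppm, CH2Cl2, rt; evaporate; then 2, sBuLi, (−)-sparteine, Et2O, −78 °C (reagent solution as in step 6); MgBr2·OEt2, reflux
Reagents that add atoms: pinacolborane, [H]B1OC(C)(C)C(C)(C)O1
Why: hydroboration then lithiation–borylation/1,2-metallate shift with the (S)-lithiated carbamate prepared from 2 as in step 6 (enantiomeric diamine) sets C25 in the opposite sense.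

Step 11
Reactants: 28 C4–C28 bromo alkene hexakis(boronate)
Product: 29 C4–C28 bromo octakis(boronate)
Conditions: B2pin2, Pt(dba)3 (3 mol%), the same TADDOL phosphonite as in step 5, THF, 60 °C
Reagents that add atoms: bis(pinacolato)diboron, CC1(C)OB(OC1(C)C)B1OC(C)(C)C(C)(C)O1
Why: catalyst-controlled Pt diboration of the only alkene sets C27 (syn to C25) and gives the primary C28 boronate.

Step 12
Reactants: 29 C4–C28 bromo octakis(boronate); 2 but-3-en-1-yl N,N-diisopropylcarbamate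
Product: 31 C4–C32 bromo alkene octakis(boronate), via boronate complex 30 (not isolated)
Conditions: 2, sBuLi, (+)-sparteine, Et2O, −78 °C, 5 h (reagent solution as in step 7); 29, −78 °C; MgBr2·OEt2, reflux
Reagents that add atoms: none
Why: primary-selective lithiation–borylation of the 1,2-bis(boronate) end with the (R)-lithiated carbamate prepared from 2 as in step 7, then 1,2-metallate shift, sets C29 anti to C27.

Step 13
Reactants: 31 C4–C32 bromo alkene octakis(boronate)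
Product: 32 C4–C32 bromo nonakis(boronate)
Conditions: HBpin, [Ir(cod)Cl]2 (1.5 mol%), dppm, CH2Cl2, rt
Reagents that add atoms: pinacolborane, [H]B1OC(C)(C)C(C)(C)O1
Why: Ir-catalysed anti-Markovnikov hydroboration converts the terminal alkene into the primary C32 boronate needed for the fragment union.

Step 14
Reactants: 32 C4–C32 bromo nonakis(boronate)
Product: 33 C4–C32 alkene nonakis(boronate)
Conditions: KOtBu, THF, 0 °C to rt
Reagents that add atoms: none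
Why: E2 elimination of the primary bromide with a bulky base unveils the C4=C5 alkene only after all chain hydroborations are finished.

Step 15
Reactants: 33 C4–C32 alkene nonakis(boronate); 10 (3R,4S)-3-hydroxy-4-methyloctyl N,N-diisopropylcarbamate
Product: 36 C4–C40 hydroxy nonakis(boronate), via dilithio carbamate 34 (not isolated), via boronate complex 35 (not isolated)
Conditions: 10 (1.5 equiv), sBuLi (3.1 equiv), (+)-sparteine (1.6 equiv), Et2O, −78 °C, 5 h; 33, −78 °C, 1 h; MgBr2·OEt2, reflux; aq NH4Cl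
Reagents that add atoms: none
Why: Proposed new method: lithiation–borylation of an unprotected γ-hydroxy carbamate through its O,C-dilithio species, in which the first sBuLi forms the lithium alkoxide, carbamoyl-directed sBuLi/(+)-sparteine deprotonation removes the pro-R α-H, the configurationally stable carbanion adds with retention to the only primary Bpin of 33, and anti-periplanar 1,2-migration of C32 with loss of the carbamate (inversion at C33) forms C32–C33 and sets C33, while the alkoxide has no β-leaving group and is simply reprotonated on work-up so that C35–OH emerges as the only free hydroxyl; the closest known reaction type is the Hoppe–Aggarwal lithiation–borylation of silyl-protected hydroxy carbamates.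

Step 16
Reactants: 36 C4–C40 hydroxy nonakis(boronate); 37 (Z)-3-iodobut-2-enoic acid
Product: 39 C35 (Z)-3-iodobut-2-enoate, via mixed anhydride 38 (not isolated)
Conditions: 37, 2,4,6-Cl3C6H2COCl, Et3N, THF, rt; then 36, DMAP, toluene, rt
Reagents that add atoms: none
Why: Yamaguchi esterification acylates the single free (hindered secondary) hydroxyl and brings in C1–C3 with the Z-iodide that fixes the alkene geometry.

Step 17
Reactants: 39 C35 (Z)-3-iodobut-2-enoate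
Product: 41 macrolactone nonakis(boronate), via alkylborane 40 (not isolated)
Conditions: 9-BBN, THF, rt; then slow addition to Pd(dppf)Cl2 (20 mol%), AsPh3, Cs2CO3, DMF/THF/H2O, 50 °C, 1 mM
Reagents that add atoms: none
Why: chemoselective hydroboration of the terminal alkene and intramolecular B-alkyl Suzuki–Miyaura coupling form C3–C4 with retention of the Z geometry and close the 36-membered ring, the secondary Bpin groups being inert to transmetalation.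

Step 18
Reactants: 41 macrolactone nonakis(boronate)
Product: 42 CNP0126363.4
Conditions: NaBO3·4H2O, THF/H2O (1:1), rt
Reagents that add atoms: sodium perborate, O=BO[O-].[Na+]
Why: perborate oxidation converts all nine C–B bonds to C–OH by 1,2-shift from boron to oxygen with retention, under conditions mild enough for the hindered enoate lactone.

## Compound list

1 | but-3-en-1-ol | C=CCCO | starting material
2 | but-3-en-1-yl N,N-diisopropylcarbamate | C=CCCOC(=O)N(C(C)C)C(C)C | intermediate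
3 | propane-1,3-diol | OCCCO | starting material
4 | propane-1,3-diyl bis(N,N-diisopropylcarbamate) | CC(C)N(C(C)C)C(=O)OCCCOC(=O)N(C(C)C)C(C)C | intermediate
5 | hex-1-ene | CCCCC=C | starting material
6 | (S)-2-(hexan-2-yl)-4,4,5,5-tetramethyl-1,3,2-dioxaborolane | CCCC[C@H](C)B2OC(C)(C)C(C)(C)O2 | intermediate
7 | (S)-1-lithio derivative of 4, (−)-sparteine complex | [Li][C@H](OC(=O)N(C(C)C)C(C)C)CCOC(=O)N(C(C)C)C(C)C | intermediate
8 | lithium boronate complex of 6 and 7 (B bonded to C36 and C35) | [Li+].CCCC[C@H](C)[B-]2(OC(C)(C)C(C)(C)O2)[C@H](OC(=O)N(C(C)C)C(C)C)CCOC(=O)N(C(C)C)C(C)C | intermediate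
9 | (3R,4S)-4-methyl-3-(4,4,5,5-tetramethyl-1,3,2-dioxaborolan-2-yl)octyl N,N-diisopropylcarbamate | CCCC[C@H](C)[C@H](B2OC(C)(C)C(C)(C)O2)CCOC(=O)N(C(C)C)C(C)C | intermediate
10 | (3R,4S)-3-hydroxy-4-methyloctyl N,N-diisopropylcarbamate (C33–C40) | CCCC[C@H](C)[C@H](O)CCOC(=O)N(C(C)C)C(C)C | intermediate
11 | 5-bromopent-1-ene | C=CCCCBr | starting material
12 | (R)-2,2'-(5-bromopentane-1,2-diyl)bis(4,4,5,5-tetramethyl-1,3,2-dioxaborolane) (C4–C8; Bpin at C7, C8) | C(B2OC(C)(C)C(C)(C)O2)[C@@H](B2OC(C)(C)C(C)(C)O2)CCCBr | intermediate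
13 | (S)-1-lithiobut-3-enyl N,N-diisopropylcarbamate, (−)-sparteine complex | [Li][C@H](OC(=O)N(C(C)C)C(C)C)CC=C | intermediate
14 | lithium boronate complex at C8 boron (carbenoid carbon C9) | [Li+].C=CC[C@@H](OC(=O)N(C(C)C)C(C)C)[B-]2(OC(C)(C)C(C)(C)O2)C[C@@H](B2OC(C)(C)C(C)(C)O2)CCCBr | intermediate
15 | C4–C12: 4-bromo, 11-ene, Bpin at C7, C9 | C=CC[C@@H](B2OC(C)(C)C(C)(C)O2)C[C@@H](B2OC(C)(C)C(C)(C)O2)CCCBr | intermediate
16 | C4–C12: 4-bromo, Bpin at C7, C9, C12 | C(B2OC(C)(C)C(C)(C)O2)CC[C@@H](B2OC(C)(C)C(C)(C)O2)C[C@@H](B2OC(C)(C)C(C)(C)O2)CCCBr | intermediate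
17 | (R)-1-lithiobut-3-enyl N,N-diisopropylcarbamate, (+)-sparteine complex | [Li][C@@H](OC(=O)N(C(C)C)C(C)C)CC=C | intermediate
18 | lithium boronate complex at C12 boron (carbenoid carbon C13) | [Li+].C=CC[C@H](OC(=O)N(C(C)C)C(C)C)[B-]2(OC(C)(C)C(C)(C)O2)CCC[C@@H](B2OC(C)(C)C(C)(C)O2)C[C@@H](B2OC(C)(C)C(C)(C)O2)CCCBr | intermediate
19 | C4–C16: 4-bromo, 15-ene, Bpin at C7, C9, C13 | C=CC[C@H](B2OC(C)(C)C(C)(C)O2)CCC[C@@H](B2OC(C)(C)C(C)(C)O2)C[C@@H](B2OC(C)(C)C(C)(C)O2)CCCBr | intermediate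
20 | C4–C16: 4-bromo, Bpin at C7, C9, C13, C16 | C(B2OC(C)(C)C(C)(C)O2)CC[C@H](B2OC(C)(C)C(C)(C)O2)CCC[C@@H](B2OC(C)(C)C(C)(C)O2)C[C@@H](B2OC(C)(C)C(C)(C)O2)CCCBr | intermediate
21 | lithium boronate complex at C16 boron (carbenoid carbon C17) | [Li+].C=CC[C@H](OC(=O)N(C(C)C)C(C)C)[B-]2(OC(C)(C)C(C)(C)O2)CCC[C@H](B2OC(C)(C)C(C)(C)O2)CCC[C@@H](B2OC(C)(C)C(C)(C)O2)C[C@@H](B2OC(C)(C)C(C)(C)O2)CCCBr | intermediate
22 | C4–C20: 4-bromo, 19-ene, Bpin at C7, C9, C13, C17 | C=CC[C@H](B2OC(C)(C)C(C)(C)O2)CCC[C@H](B2OC(C)(C)C(C)(C)O2)CCC[C@@H](B2OC(C)(C)C(C)(C)O2)C[C@@H](B2OC(C)(C)C(C)(C)O2)CCCBr | intermediate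
23 | C4–C20: 4-bromo, Bpin at C7, C9, C13, C17, C20 | C(B2OC(C)(C)C(C)(C)O2)CC[C@H](B2OC(C)(C)C(C)(C)O2)CCC[C@H](B2OC(C)(C)C(C)(C)O2)CCC[C@@H](B2OC(C)(C)C(C)(C)O2)C[C@@H](B2OC(C)(C)C(C)(C)O2)CCCBr | intermediate
24 | lithium boronate complex at C20 boron (carbenoid carbon C21) | [Li+].C=CC[C@H](OC(=O)N(C(C)C)C(C)C)[B-]2(OC(C)(C)C(C)(C)O2)CCC[C@H](B2OC(C)(C)C(C)(C)O2)CCC[C@H](B2OC(C)(C)C(C)(C)O2)CCC[C@@H](B2OC(C)(C)C(C)(C)O2)C[C@@H](B2OC(C)(C)C(C)(C)O2)CCCBr | intermediate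
25 | C4–C24: 4-bromo, 23-ene, Bpin at C7, C9, C13, C17, C21 | C=CC[C@H](B2OC(C)(C)C(C)(C)O2)CCC[C@H](B2OC(C)(C)C(C)(C)O2)CCC[C@H](B2OC(C)(C)C(C)(C)O2)CCC[C@@H](B2OC(C)(C)C(C)(C)O2)C[C@@H](B2OC(C)(C)C(C)(C)O2)CCCBr | intermediate
26 | C4–C24: 4-bromo, Bpin at C7, C9, C13, C17, C21, C24 | C(B2OC(C)(C)C(C)(C)O2)CC[C@H](B2OC(C)(C)C(C)(C)O2)CCC[C@H](B2OC(C)(C)C(C)(C)O2)CCC[C@H](B2OC(C)(C)C(C)(C)O2)CCC[C@@H](B2OC(C)(C)C(C)(C)O2)C[C@@H](B2OC(C)(C)C(C)(C)O2)CCCBr | intermediate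
27 | lithium boronate complex at C24 boron (carbenoid carbon C25) | [Li+].C=CC[C@@H](OC(=O)N(C(C)C)C(C)C)[B-]2(OC(C)(C)C(C)(C)O2)CCC[C@H](B2OC(C)(C)C(C)(C)O2)CCC[C@H](B2OC(C)(C)C(C)(C)O2)CCC[C@H](B2OC(C)(C)C(C)(C)O2)CCC[C@@H](B2OC(C)(C)C(C)(C)O2)C[C@@H](B2OC(C)(C)C(C)(C)O2)CCCBr | intermediate
28 | C4–C28: 4-bromo, 27-ene, Bpin at C7, C9, C13, C17, C21, C25 | C=CC[C@@H](B2OC(C)(C)C(C)(C)O2)CCC[C@H](B2OC(C)(C)C(C)(C)O2)CCC[C@H](B2OC(C)(C)C(C)(C)O2)CCC[C@H](B2OC(C)(C)C(C)(C)O2)CCC[C@@H](B2OC(C)(C)C(C)(C)O2)C[C@@H](B2OC(C)(C)C(C)(C)O2)CCCBr | intermediate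
29 | C4–C28: 4-bromo, Bpin at C7, C9, C13, C17, C21, C25, C27, C28 | C(B2OC(C)(C)C(C)(C)O2)[C@@H](B2OC(C)(C)C(C)(C)O2)C[C@@H](B2OC(C)(C)C(C)(C)O2)CCC[C@H](B2OC(C)(C)C(C)(C)O2)CCC[C@H](B2OC(C)(C)C(C)(C)O2)CCC[C@H](B2OC(C)(C)C(C)(C)O2)CCC[C@@H](B2OC(C)(C)C(C)(C)O2)C[C@@H](B2OC(C)(C)C(C)(C)O2)CCCBr | intermediate
30 | lithium boronate complex at C28 boron (carbenoid carbon C29) | [Li+].C=CC[C@H](OC(=O)N(C(C)C)C(C)C)[B-]2(OC(C)(C)C(C)(C)O2)C[C@@H](B2OC(C)(C)C(C)(C)O2)C[C@@H](B2OC(C)(C)C(C)(C)O2)CCC[C@H](B2OC(C)(C)C(C)(C)O2)CCC[C@H](B2OC(C)(C)C(C)(C)O2)CCC[C@H](B2OC(C)(C)C(C)(C)O2)CCC[C@@H](B2OC(C)(C)C(C)(C)O2)C[C@@H](B2OC(C)(C)C(C)(C)O2)CCCBr | intermediate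
31 | C4–C32: 4-bromo, 31-ene, Bpin at C7, C9, C13, C17, C21, C25, C27, C29 | C=CC[C@H](B2OC(C)(C)C(C)(C)O2)C[C@@H](B2OC(C)(C)C(C)(C)O2)C[C@@H](B2OC(C)(C)C(C)(C)O2)CCC[C@H](B2OC(C)(C)C(C)(C)O2)CCC[C@H](B2OC(C)(C)C(C)(C)O2)CCC[C@H](B2OC(C)(C)C(C)(C)O2)CCC[C@@H](B2OC(C)(C)C(C)(C)O2)C[C@@H](B2OC(C)(C)C(C)(C)O2)CCCBr | intermediate
32 | C4–C32: 4-bromo, Bpin at C7, C9, C13, C17, C21, C25, C27, C29, C32 | C(B2OC(C)(C)C(C)(C)O2)CC[C@H](B2OC(C)(C)C(C)(C)O2)C[C@@H](B2OC(C)(C)C(C)(C)O2)C[C@@H](B2OC(C)(C)C(C)(C)O2)CCC[C@H](B2OC(C)(C)C(C)(C)O2)CCC[C@H](B2OC(C)(C)C(C)(C)O2)CCC[C@H](B2OC(C)(C)C(C)(C)O2)CCC[C@@H](B2OC(C)(C)C(C)(C)O2)C[C@@H](B2OC(C)(C)C(C)(C)O2)CCCBr | intermediate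
33 | C4–C32: 4-ene, Bpin at C7, C9, C13, C17, C21, C25, C27, C29, C32 | C(B2OC(C)(C)C(C)(C)O2)CC[C@H](B2OC(C)(C)C(C)(C)O2)C[C@@H](B2OC(C)(C)C(C)(C)O2)C[C@@H](B2OC(C)(C)C(C)(C)O2)CCC[C@H](B2OC(C)(C)C(C)(C)O2)CCC[C@H](B2OC(C)(C)C(C)(C)O2)CCC[C@H](B2OC(C)(C)C(C)(C)O2)CCC[C@@H](B2OC(C)(C)C(C)(C)O2)C[C@@H](B2OC(C)(C)C(C)(C)O2)CC=C | intermediate
34 | O,C-dilithio derivative of 10 (lithium alkoxide at C35, (R)-lithio at C33), (+)-sparteine complex | [Li+].[Li][C@@H](OC(=O)N(C(C)C)C(C)C)C[C@@H]([O-])[C@@H](C)CCCC | intermediate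
35 | dilithium alkoxide boronate complex at C32 boron (carbenoid carbon C33) | [Li+].[Li+].CCCC[C@H](C)[C@H]([O-])C[C@H](OC(=O)N(C(C)C)C(C)C)[B-]2(OC(C)(C)C(C)(C)O2)CCC[C@H](B2OC(C)(C)C(C)(C)O2)C[C@@H](B2OC(C)(C)C(C)(C)O2)C[C@@H](B2OC(C)(C)C(C)(C)O2)CCC[C@H](B2OC(C)(C)C(C)(C)O2)CCC[C@H](B2OC(C)(C)C(C)(C)O2)CCC[C@H](B2OC(C)(C)C(C)(C)O2)CCC[C@@H](B2OC(C)(C)C(C)(C)O2)C[C@@H](B2OC(C)(C)C(C)(C)O2)CC=C | intermediate
36 | C4–C40: 4-ene, 35-ol, 36-methyl, Bpin at C7, C9, C13, C17, C21, C25, C27, C29, C33 | CCCC[C@H](C)[C@H](O)C[C@H](B2OC(C)(C)C(C)(C)O2)CCC[C@H](B2OC(C)(C)C(C)(C)O2)C[C@@H](B2OC(C)(C)C(C)(C)O2)C[C@@H](B2OC(C)(C)C(C)(C)O2)CCC[C@H](B2OC(C)(C)C(C)(C)O2)CCC[C@H](B2OC(C)(C)C(C)(C)O2)CCC[C@H](B2OC(C)(C)C(C)(C)O2)CCC[C@@H](B2OC(C)(C)C(C)(C)O2)C[C@@H](B2OC(C)(C)C(C)(C)O2)CC=C | intermediate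
37 | (Z)-3-iodobut-2-enoic acid | C/C(I)=C/C(=O)O | starting material
38 | (Z)-3-iodobut-2-enoic 2,4,6-trichlorobenzoic anhydride | C/C(I)=C/C(=O)OC(=O)c1c(Cl)cc(Cl)cc1Cl | intermediate
39 | (Z)-3-iodobut-2-enoate of 36 at C35–O | CCCC[C@H](C)[C@H](OC(=O)/C=C(\I)C)C[C@H](B2OC(C)(C)C(C)(C)O2)CCC[C@H](B2OC(C)(C)C(C)(C)O2)C[C@@H](B2OC(C)(C)C(C)(C)O2)C[C@@H](B2OC(C)(C)C(C)(C)O2)CCC[C@H](B2OC(C)(C)C(C)(C)O2)CCC[C@H](B2OC(C)(C)C(C)(C)O2)CCC[C@H](B2OC(C)(C)C(C)(C)O2)CCC[C@@H](B2OC(C)(C)C(C)(C)O2)C[C@@H](B2OC(C)(C)C(C)(C)O2)CC=C | intermediate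
40 | 39 with C4 bonded to 9-borabicyclo[3.3.1]nonan-9-yl (C4=C5 hydroborated) | CCCC[C@H](C)[C@H](OC(=O)/C=C(\I)C)C[C@H](B2OC(C)(C)C(C)(C)O2)CCC[C@H](B2OC(C)(C)C(C)(C)O2)C[C@@H](B2OC(C)(C)C(C)(C)O2)C[C@@H](B2OC(C)(C)C(C)(C)O2)CCC[C@H](B2OC(C)(C)C(C)(C)O2)CCC[C@H](B2OC(C)(C)C(C)(C)O2)CCC[C@H](B2OC(C)(C)C(C)(C)O2)CCC[C@@H](B2OC(C)(C)C(C)(C)O2)C[C@@H](B2OC(C)(C)C(C)(C)O2)CCCB3C4CCCC3CCC4 | intermediate
41 | 36-membered (2Z)-lactone with Bpin in place of OH at C7, C9, C13, C17, C21, C25, C27, C29, C33 | CCCC[C@H](C)[C@H]1C[C@H](B2OC(C)(C)C(C)(C)O2)CCC[C@H](B2OC(C)(C)C(C)(C)O2)C[C@@H](B2OC(C)(C)C(C)(C)O2)C[C@@H](B2OC(C)(C)C(C)(C)O2)CCC[C@H](B2OC(C)(C)C(C)(C)O2)CCC[C@H](B2OC(C)(C)C(C)(C)O2)CCC[C@H](B2OC(C)(C)C(C)(C)O2)CCC[C@@H](B2OC(C)(C)C(C)(C)O2)C[C@@H](B2OC(C)(C)C(C)(C)O2)CCC/C(C)=C\C(=O)O1 | intermediate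
42 | CNP0126363.4 | CCCC[C@H](C)[C@H]1C[C@H](O)CCC[C@H](O)C[C@@H](O)C[C@@H](O)CCC[C@H](O)CCC[C@H](O)CCC[C@H](O)CCC[C@@H](O)C[C@@H](O)CCC/C(C)=C\C(=O)O1 | target

## Step count and risks

Total step count: 18. Longest linear sequence: 14 steps (11 → 42, steps 5–18).

Three steps most likely to fail:

Step 15 (the proposed new step). The lithium alkoxide may aggregate with sBuLi/(+)-sparteine and erode the selectivity or rate of α-lithiation. Fallback with known chemistry: setting out from 10, TESCl/imidazole gives (3R,4S)-4-methyl-3-(triethylsilyloxy)octyl N,N-diisopropylcarbamate F1. Standard sBuLi/(+)-sparteine lithiation gives the lithiated carbamate F2, which is borylated with 33 to the boronate complex F3 and rearranges (MgBr2·OEt2, reflux) to the C35 triethylsilyl ether F4. HF·pyridine then removes the silyl group and the route is rejoined at 36.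

Step 16. The hydroxyl is hindered and sits next to a Lewis-acidic boron, and DMAP can isomerise the Z-iodoenoate. Fallback: setting out from 36, but-2-ynoic acid with DCC/DMAP (through the O-acylisourea F5) gives the C35 but-2-ynoate F6. Anti-hydroiodination of the ynoate with NaI in AcOH then gives the Z-iodoenoate, coming back at 39.

Step 17. The 36-membered B-alkyl Suzuki ring closure may lose to oligomerisation or protodeboronation at high dilution. Fallback: setting out from 36, 9-BBN gives the borane F7 (C4–B and O–B). Intermolecular Suzuki coupling with 37 (as its caesium salt; Pd(dppf)Cl2, AsPh3, Cs2CO3) gives the seco acid F8. Shiina macrolactonisation (2-methyl-6-nitrobenzoic anhydride, DMAP, through the mixed anhydride F9) closes the ring at the C35–O bond instead and returns to the route at 41.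

## Further compounds

F1 | step 15 | (3R,4S)-4-methyl-3-(triethylsilyloxy)octyl N,N-diisopropylcarbamate | CCCC[C@H](C)[C@H](O[Si](CC)(CC)CC)CCOC(=O)N(C(C)C)C(C)C
F2 | step 15 | (R)-1-lithio derivative of F1, (+)-sparteine complex | [Li][C@@H](OC(=O)N(C(C)C)C(C)C)C[C@@H](O[Si](CC)(CC)CC)[C@@H](C)CCCC
F3 | step 15 | lithium boronate complex of F2 with the C32 boron of 33 | [Li+].CCCC[C@H](C)[C@H](O[Si](CC)(CC)CC)C[C@H](OC(=O)N(C(C)C)C(C)C)[B-]2(OC(C)(C)C(C)(C)O2)CCC[C@H](B2OC(C)(C)C(C)(C)O2)C[C@@H](B2OC(C)(C)C(C)(C)O2)C[C@@H](B2OC(C)(C)C(C)(C)O2)CCC[C@H](B2OC(C)(C)C(C)(C)O2)CCC[C@H](B2OC(C)(C)C(C)(C)O2)CCC[C@H](B2OC(C)(C)C(C)(C)O2)CCC[C@@H](B2OC(C)(C)C(C)(C)O2)C[C@@H](B2OC(C)(C)C(C)(C)O2)CC=C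
F4 | step 15 | C35 triethylsilyl ether of 36 | CCCC[C@H](C)[C@H](O[Si](CC)(CC)CC)C[C@H](B2OC(C)(C)C(C)(C)O2)CCC[C@H](B2OC(C)(C)C(C)(C)O2)C[C@@H](B2OC(C)(C)C(C)(C)O2)C[C@@H](B2OC(C)(C)C(C)(C)O2)CCC[C@H](B2OC(C)(C)C(C)(C)O2)CCC[C@H](B2OC(C)(C)C(C)(C)O2)CCC[C@H](B2OC(C)(C)C(C)(C)O2)CCC[C@@H](B2OC(C)(C)C(C)(C)O2)C[C@@H](B2OC(C)(C)C(C)(C)O2)CC=C
F5 | step 16 | O-(but-2-ynoyl)-N,N'-dicyclohexylisourea | CC#CC(=O)OC(=NC1CCCCC1)NC1CCCCC1
F6 | step 16 | C35 but-2-ynoate of 36 | CCCC[C@H](C)[C@H](OC(=O)C#CC)C[C@H](B2OC(C)(C)C(C)(C)O2)CCC[C@H](B2OC(C)(C)C(C)(C)O2)C[C@@H](B2OC(C)(C)C(C)(C)O2)C[C@@H](B2OC(C)(C)C(C)(C)O2)CCC[C@H](B2OC(C)(C)C(C)(C)O2)CCC[C@H](B2OC(C)(C)C(C)(C)O2)CCC[C@H](B2OC(C)(C)C(C)(C)O2)CCC[C@@H](B2OC(C)(C)C(C)(C)O2)C[C@@H](B2OC(C)(C)C(C)(C)O2)CC=C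
F7 | step 17 | 36 with 9-BBN on C4 and on the C35 oxygen | CCCC[C@H](C)[C@H](OB3C4CCCC3CCC4)C[C@H](B2OC(C)(C)C(C)(C)O2)CCC[C@H](B2OC(C)(C)C(C)(C)O2)C[C@@H](B2OC(C)(C)C(C)(C)O2)C[C@@H](B2OC(C)(C)C(C)(C)O2)CCC[C@H](B2OC(C)(C)C(C)(C)O2)CCC[C@H](B2OC(C)(C)C(C)(C)O2)CCC[C@H](B2OC(C)(C)C(C)(C)O2)CCC[C@@H](B2OC(C)(C)C(C)(C)O2)C[C@@H](B2OC(C)(C)C(C)(C)O2)CCCB3C4CCCC3CCC4
F8 | step 17 | (2Z)-seco acid: C1 acid, 35-ol, Bpin at C7, C9, C13, C17, C21, C25, C27, C29, C33 | CCCC[C@H](C)[C@H](O)C[C@H](B2OC(C)(C)C(C)(C)O2)CCC[C@H](B2OC(C)(C)C(C)(C)O2)C[C@@H](B2OC(C)(C)C(C)(C)O2)C[C@@H](B2OC(C)(C)C(C)(C)O2)CCC[C@H](B2OC(C)(C)C(C)(C)O2)CCC[C@H](B2OC(C)(C)C(C)(C)O2)CCC[C@H](B2OC(C)(C)C(C)(C)O2)CCC[C@@H](B2OC(C)(C)C(C)(C)O2)C[C@@H](B2OC(C)(C)C(C)(C)O2)CCC/C(C)=C\C(=O)O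
F9 | step 17 | mixed anhydride of F8 with 2-methyl-6-nitrobenzoic acid | CCCC[C@H](C)[C@H](O)C[C@H](B2OC(C)(C)C(C)(C)O2)CCC[C@H](B2OC(C)(C)C(C)(C)O2)C[C@@H](B2OC(C)(C)C(C)(C)O2)C[C@@H](B2OC(C)(C)C(C)(C)O2)CCC[C@H](B2OC(C)(C)C(C)(C)O2)CCC[C@H](B2OC(C)(C)C(C)(C)O2)CCC[C@H](B2OC(C)(C)C(C)(C)O2)CCC[C@@H](B2OC(C)(C)C(C)(C)O2)C[C@@H](B2OC(C)(C)C(C)(C)O2)CCC/C(C)=C\C(=O)OC(=O)c3c(C)cccc3[N+](=O)[O-]
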